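**Direct plan and its weak points**

A direct plan would make ring A first as the symmetrical triol A1, acylate its one free carbon with a methoxyacetyl unit and close the pyranone with a one-carbon DMF/MsCl reagent to the 2-unsubstituted 3-methoxychromone A2, and only then attach ring B by zincating A2 at C2 and adding it to the quinone A3 under monovalent rhodium catalysis.
(a) The final union of C2-metallated A2 with A3 would be the weakest step: it has no close precedent, must choose C5 of A3 over C6 and C3, pairs an electron-rich organozinc with an oxidising quinone, and stakes all material on the last operation.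
(b) The one-pot acylation/one-carbon closure to A2 would be the second: a protocol made for benzylic CH2 groups would have to work on a CH2(OMe) ketone carrying three free phenols in the presence of MsCl, and it gives a base-sensitive chromone that still lacks ring B.
(c) The transient silyl ethers put on and taken off around that single bond would add handling without building anything.

**Retrosynthetic overview of the new route**

- Key disconnection: C4–C4a and O1–C2 are cut together, giving the ring A triol 6 and the α-methoxy β-keto ester 14, which already holds ring B, C2, C3 with its OMe, and C4.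
- Feature used: ring A is a 2,4-dimethoxyphloroglucinol whose only unsubstituted carbon (C4a) lies between two symmetry-equivalent hydroxyls (future O1 and 5-OH), so an acylketene can acylate one carbon only and either hydroxyl closes to the same chromone.
- Ring order: rings A and B are aromatic from the start; ring C is formed last in one thermal step (Mentzer-type), leaving only hydrogenolysis of two benzyl ethers.
- Avoided by design: no C2 metallation, no quinone partner, no one-carbon closure, no silyl shuffling; the ring B oxygen pattern is fixed early by a para-selective formylation.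

Key step: step 7

Assumption: aldol 13 and keto ester 14 are carried on as stereoisomer and tautomer mixtures, since both propanoate stereocentres end as sp2 carbons of ring C.

**Route**

Step 1
Reactants: 1 2,6-dimethoxyphenol
Product: 3 3,5-dibromo-2,6-dimethoxyphenyl acetate, via 2,6-dimethoxyphenyl acetate 2 (not isolated)
Conditions: Ac2O (1.5 equiv), NaOAc (4 equiv), AcOH, 100 °C; then Br2 (2.1 equiv), 20 to 40 °C
Reagents that add atoms: acetic anhydride CC(=O)OC(C)=O; bromine BrBr
Why: O-acetylation followed by electrophilic aromatic bromination should work because, with the phenol masked as its ester, the two methoxy groups direct both bromines to C3 and C5 (each ortho to one OMe and para to the other) while acetate buffers the HBr.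

Step 2
Reactants: 3 3,5-dibromo-2,6-dimethoxyphenyl acetate
Product: 6 2,4-dimethoxybenzene-1,3,5-triol, via dibromophenol 4 (not isolated), via bromoresorcinol 5 (not isolated)
Conditions: Cu(acac)2 (10 mol %), N,N'-bis(4-hydroxy-2,6-dimethylphenyl)oxalamide (10 mol %), LiOH·H2O (8 equiv), degassed DMSO/H2O 4:1, 80 °C, Ar; then aq HCl to pH 3 under Ar
Reagents that add atoms: lithium hydroxide monohydrate O.[Li+].[OH-]
Why: Saponification followed by copper/oxalamide-catalysed Ullmann-type hydroxylation of both aryl bromides should give the mirror-symmetric triol, which is acidified under argon before isolation because its phenoxide is air-sensitive.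

Step 3
Reactants: 7 2-methoxybenzene-1,4-diol
Product: 8 1,4-bis(benzyloxy)-2-methoxybenzene
Conditions: BnBr (2.3 equiv), K2CO3 (3 equiv), DMF, 60 °C, Ar
Reagents that add atoms: benzyl bromide BrCc1ccccc1
Why: Williamson etherification of both phenols masks the hydroquinone as benzyl ethers that resist oxidation, survive the thermal key step and leave by hydrogenolysis at the end.

Step 4
Reactants: 8 1,4-bis(benzyloxy)-2-methoxybenzene
Product: 10 2,5-bis(benzyloxy)-4-methoxybenzaldehyde, via iminium chloride 9 (not isolated)
Conditions: POCl3 (1.5 equiv), DMF, 0 to 75 °C; then aq NaOAc, 60 °C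
Reagents that add atoms: N,N-dimethylformamide CN(C)C=O; water O
Why: Vilsmeier–Haack formylation should attack the carbon para to the methoxy group and ortho to a benzyloxy group, the most activated and least hindered site, just as 1,2,4-trialkoxybenzenes give 2,4,5-trialkoxybenzaldehydes, and this fixes the ring B pattern (2'-O, 4'-OMe, 5'-O).

Step 5
Reactants: 10 2,5-bis(benzyloxy)-4-methoxybenzaldehyde; 11 methyl methoxyacetate
Product: 13 methyl 3-[2,5-bis(benzyloxy)-4-methoxyphenyl]-3-hydroxy-2-methoxypropanoate (mixture of racemic diastereomers), via lithium enolate 12 (not isolated)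
Conditions: 11 (1.2 equiv), LiN(iPr)2 (1.15 equiv), THF, -78 °C; then 10, -78 °C; AcOH quench
Reagents that add atoms: none
Why: Aldol addition of the lithium ester enolate to the non-enolisable aldehyde should be clean at low temperature; the two new stereocentres form without control, which is of no consequence because both are removed in steps 6 and 7.

Step 6
Reactants: 13 methyl 3-[2,5-bis(benzyloxy)-4-methoxyphenyl]-3-hydroxy-2-methoxypropanoate
Product: 14 methyl 3-[2,5-bis(benzyloxy)-4-methoxyphenyl]-2-methoxy-3-oxopropanoate (racemic, keto–enol mixture)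
Conditions: Dess–Martin periodinane (1.3 equiv), CH2Cl2, 0 to 25 °C
Reagents that add atoms: none
Why: Dess–Martin oxidation of the benzylic secondary alcohol should give the β-keto ester under neutral conditions that spare the benzyl ethers and the electron-rich ring; the remaining CH(OMe) centre is enolisable and becomes C3 in step 7.

Step 7
Reactants: 6 2,4-dimethoxybenzene-1,3,5-triol; 14 methyl 3-[2,5-bis(benzyloxy)-4-methoxyphenyl]-2-methoxy-3-oxopropanoate
Product: 17 2-[2,5-bis(benzyloxy)-4-methoxyphenyl]-5,7-dihydroxy-3,6,8-trimethoxy-4H-chromen-4-one, via aroylketene 15 (not isolated), via acylphloroglucinol 16 (not isolated)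
Conditions: 6 (1.3 equiv), Ph2O (minimal), 240 °C, Ar sweep, MeOH and H2O distilled out
Reagents that add atoms: none
Why: On heating, the enol form of 14 should lose methanol through a six-membered transition state to give the aroyl(methoxy)ketene 15, which acylates triol 6 at its only unsubstituted ring carbon (the future C4a; any aryl ester formed at oxygen is itself a ketene source and returns to 15) to give the 2-acylphloroglucinol 16. The phenol next to the new ketone then adds to the ring B carbonyl (6-exo-trig) and the hemiketal loses water, so ring C closes last, after the C4–C4a bond and at O1–C2. The closest known reaction type is the Mentzer pyrone synthesis, the uncatalysed thermal condensation of phloroglucinol with aroylacetic esters to 5,7-dihydroxyflavones, in which α-substituted keto esters deliver 3-substituted chromones. No stereocentre is formed, and the racemic CH(OMe) centre of 14 becomes the sp2 carbon C3. The step needs the chromone and not the Pechmann (coumarin) mode of closure, which the acid-free conditions should secure because the ketene acylates carbon before a phenol can attack the ketone; it needs no regiocontrol on ring A, since C4a is the single free position and the two flanking hydroxyls are equivalent by the mirror symmetry of 6. The benzyl ethers on ring B keep its 2'-oxygen from trapping the ketene as a 4-hydroxycoumarin.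

Step 8
Reactants: 17 2-[2,5-bis(benzyloxy)-4-methoxyphenyl]-5,7-dihydroxy-3,6,8-trimethoxy-4H-chromen-4-one
Product: 18 5,7,2',5'-tetrahydroxy-3,6,8,4'-tetramethoxyflavone
Conditions: H2 (1 atm), Pd/C (10 wt %), EtOAc/MeOH, 25 °C; filtration and evaporation under Ar
Reagents that add atoms: none
Why: Hydrogenolysis of the two aryl benzyl ethers over palladium on carbon should leave the tetrasubstituted C2=C3 bond of the chromone and all methyl ethers untouched; the product is handled under argon because ring B is then a free methoxyhydroquinone, and no stereocentre is present.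

**Compound list**

1 | 2,6-dimethoxyphenol | COc1cccc(OC)c1O | starting material
2 | 2,6-dimethoxyphenyl acetate | CC(=O)Oc1c(OC)cccc1OC | intermediate
3 | 3,5-dibromo-2,6-dimethoxyphenyl acetate | CC(=O)Oc1c(OC)c(Br)cc(Br)c1OC | intermediate
4 | 3,5-dibromo-2,6-dimethoxyphenol (present as lithium phenoxide) | COc1c(Br)cc(Br)c(OC)c1O | intermediate
5 | 5-bromo-2,4-dimethoxybenzene-1,3-diol (present as lithium phenoxide) | COc1c(O)cc(Br)c(OC)c1O | intermediate
6 | 2,4-dimethoxybenzene-1,3,5-triol | COc1c(O)cc(O)c(OC)c1O | intermediate
7 | 2-methoxybenzene-1,4-diol (2-methoxyhydroquinone) | COc1cc(O)ccc1O | starting material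
8 | 1,4-bis(benzyloxy)-2-methoxybenzene | COc1cc(OCc2ccccc2)ccc1OCc1ccccc1 | intermediate
9 | N-[2,5-bis(benzyloxy)-4-methoxybenzylidene]-N-methylmethanaminium chloride | COc1cc(OCc2ccccc2)c(C=[N+](C)C)cc1OCc1ccccc1.[Cl-] | intermediate
10 | 2,5-bis(benzyloxy)-4-methoxybenzaldehyde | COc1cc(OCc2ccccc2)c(C=O)cc1OCc1ccccc1 | intermediate
11 | methyl methoxyacetate | COCC(=O)OC | starting material
12 | lithium 1,2-dimethoxyethen-1-olate (ester enolate of 11) | [Li+].[O-]C(OC)=COC | intermediate
13 | methyl 3-[2,5-bis(benzyloxy)-4-methoxyphenyl]-3-hydroxy-2-methoxypropanoate (mixture of racemic diastereomers) | COC(=O)C(OC)C(O)c1cc(OCc2ccccc2)c(OC)cc1OCc1ccccc1 | intermediate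
14 | methyl 3-[2,5-bis(benzyloxy)-4-methoxyphenyl]-2-methoxy-3-oxopropanoate (racemic) | COC(=O)C(OC)C(=O)c1cc(OCc2ccccc2)c(OC)cc1OCc1ccccc1 | intermediate
15 | [2,5-bis(benzyloxy)-4-methoxybenzoyl](methoxy)ketene | COC(=C=O)C(=O)c1cc(OCc2ccccc2)c(OC)cc1OCc1ccccc1 | intermediate
16 | 1-[2,5-bis(benzyloxy)-4-methoxyphenyl]-2-methoxy-3-(2,4,6-trihydroxy-3,5-dimethoxyphenyl)propane-1,3-dione (racemic) | COC(C(=O)c1cc(OCc2ccccc2)c(OC)cc1OCc1ccccc1)C(=O)c1c(O)c(OC)c(O)c(OC)c1O | intermediate
17 | 2-[2,5-bis(benzyloxy)-4-methoxyphenyl]-5,7-dihydroxy-3,6,8-trimethoxy-4H-chromen-4-one | COc1cc(OCc2ccccc2)c(-c2oc3c(OC)c(O)c(OC)c(O)c3c(=O)c2OC)cc1OCc1ccccc1 | intermediate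
18 | 5,7,2',5'-tetrahydroxy-3,6,8,4'-tetramethoxyflavone, i.e. 2-(2,5-dihydroxy-4-methoxyphenyl)-5,7-dihydroxy-3,6,8-trimethoxy-4H-chromen-4-one (achiral) | COc1cc(O)c(-c2oc3c(OC)c(O)c(OC)c(O)c3c(=O)c2OC)cc1O | target

**Step count and risks**

Total step count: 8. Longest linear sequence: 6 steps (7 → 8 → 10 → 13 → 14 → 17 → 18); the ring A branch (1 → 3 → 6) has 2 steps.

Steps most likely to fail:

1. Step 7. The ketene may be consumed at oxygen without acyl migration to carbon, ring closure may take the coumarin mode, or benzyl groups may be lost or transferred at 240 °C. The fallback is an Allan–Robinson sequence that sets out from 6 and 10 and comes back at 17. Triol 6 would be C-acylated with methoxyacetic acid in BF3·OEt2 at 85 °C to 1-(2,4,6-trihydroxy-3,5-dimethoxyphenyl)-2-methoxyethan-1-one F1. Aldehyde 10 would be oxidised (NaClO2, NaH2PO4, 2-methylbut-2-ene, tBuOH/H2O) to 2,5-bis(benzyloxy)-4-methoxybenzoic acid F2 and dehydrated with dicyclohexylcarbodiimide to 2,5-bis(benzyloxy)-4-methoxybenzoic anhydride F3. Heating F1 with F3 and Et3N at 160 °C should give the flavone as its 7-O-[2,5-bis(benzyloxy)-4-methoxybenzoyl] ester F4, and brief KOH in aqueous ethanol should cleave that ester to 17.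

2. Step 2. The second substitution may stall, bromine may be lost reductively, or the triphenoxide may be oxidised in hot aqueous base. The fallback sets out from 3 and comes back at 6 by carbon–boron oxidation in place of Ullmann-type coupling. Double Miyaura borylation (B2pin2, Pd(dppf)Cl2, KOAc, dioxane, 90 °C) should give 2,6-dimethoxy-3,5-bis(4,4,5,5-tetramethyl-1,3,2-dioxaborolan-2-yl)phenyl acetate F5. Oxidation with H2O2 and aqueous NaOH in THF at 0 °C, which also cleaves the acetate, followed by acidification under argon, should give 6.

3. Step 8. The second debenzylation may be slow on a poisoned catalyst, or the freed ring B hydroquinone may be oxidised by air to the quinone during filtration. The fallback sets out from 17 and comes back at 18 by Lewis-acid cleavage in place of hydrogenolysis: BCl3 with pentamethylbenzene as benzyl-cation scavenger in CH2Cl2 at -78 °C, then a methanol quench. This is homogeneous, needs no filtration in air, and is cold and brief enough to spare the methyl ethers; it makes no new compound.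

**Further compounds**

F1 | step 7 | 1-(2,4,6-trihydroxy-3,5-dimethoxyphenyl)-2-methoxyethan-1-one | COCC(=O)c1c(O)c(OC)c(O)c(OC)c1O
F2 | step 7 | 2,5-bis(benzyloxy)-4-methoxybenzoic acid | COc1cc(OCc2ccccc2)c(C(=O)O)cc1OCc1ccccc1
F3 | step 7 | 2,5-bis(benzyloxy)-4-methoxybenzoic anhydride | COc1cc(OCc2ccccc2)c(C(=O)OC(=O)c2cc(OCc3ccccc3)c(OC)cc2OCc2ccccc2)cc1OCc1ccccc1
F4 | step 7 | 2-[2,5-bis(benzyloxy)-4-methoxyphenyl]-5-hydroxy-3,6,8-trimethoxy-4-oxo-4H-chromen-7-yl 2,5-bis(benzyloxy)-4-methoxybenzoate | COc1cc(OCc2ccccc2)c(-c2oc3c(OC)c(OC(=O)c4cc(OCc5ccccc5)c(OC)cc4OCc4ccccc4)c(OC)c(O)c3c(=O)c2OC)cc1OCc1ccccc1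
F5 | step 2 | 2,6-dimethoxy-3,5-bis(4,4,5,5-tetramethyl-1,3,2-dioxaborolan-2-yl)phenyl acetate | CC(=O)Oc1c(OC)c(B2OC(C)(C)C(C)(C)O2)cc(B2OC(C)(C)C(C)(C)O2)c1OC
F0 | step 8 | none | none
A1 | direct plan | 2,4-dimethoxybenzene-1,3,5-triol | COc1c(O)cc(O)c(OC)c1O
A2 | direct plan | 5,7-dihydroxy-3,6,8-trimethoxy-4H-chromen-4-one | COc1coc2c(OC)c(O)c(OC)c(O)c2c1=O
A3 | direct plan | 2-methoxy-1,4-benzoquinone | COC1=CC(=O)C=CC1=O
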